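**Retrosynthetic overview**

1. The cyclobutane is cut across C1–C2 (between the two CH–CO2H carbons) and C3–C4 (between the two fully substituted carbons). This gives two molecules of the achiral (E)-3-(4-methoxy-3-methyl-2-oxo-2H-pyran-6-yl)but-2-enoic acid, to be joined by a head-to-head, syn [2+2] photocycloaddition at the most hindered bond of the target.
2. Enabling feature: the four-membered ring consists of two identical CH(CO2H)–C(CH3)(pyronyl) units related by a mirror plane through the midpoints of C1–C2 and C3–C4, and the two CO2H groups on C1/C2 are cis. Both can therefore be esterified to the peri oxygens of naphthalene-1,8-diol, which stacks the two enoate C=C bonds parallel for an intramolecular cycloaddition and is removed afterwards by hydrolysis.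
3. The monomer acid comes from ethyl 2-methylacetoacetate (pyrone C2–C5 and the 3-methyl group) and tert-butyl (E)-3-methyl-4-oxobut-2-enoate (pyrone C6 and the whole side chain, alkene geometry included): dianion aldol, oxidation, lactonisation, O-methylation, tert-butyl ester cleavage.
4. Ring order: 2-pyrone ring (step 4), then the cyclobutane together with a temporary nine-membered dilactone (step 8), then opening of the dilactone (step 9).

Key step: step 8

Remark on the chemistry: the four stereodescriptors of the target describe a meso compound (pyronyls cis to each other, carboxyls cis to each other, each pyronyl trans to the neighbouring carboxyl). The compound as drawn is therefore achiral, and only relative configuration has to be controlled.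

**Route**

Step 1
Reactants: 1 tert-butyl 3-methylbut-2-enoate
Product: 2 tert-butyl (2E)-3-methyl-4-oxobut-2-enoate
Conditions: SeO2 (1.1 equiv), 1,4-dioxane, 80–100 °C
Reagents that add atoms: selenium dioxide, O=[Se]=O
Why: Riley allylic oxidation (ene reaction, then [2,3]-sigmatropic shift) attacks the methyl group trans to the ester of a 3,3-dimethylacrylate and should give the E-configured 4-oxo enoate directly.

Step 2
Reactants: 2 tert-butyl (2E)-3-methyl-4-oxobut-2-enoate; 3 ethyl 2-methyl-3-oxobutanoate
Product: 5 1-tert-butyl 8-ethyl (2E)-4-hydroxy-3,7-dimethyl-6-oxooct-2-enedioate (mixture of diastereomers), via dilithium dianion of the keto ester 4 (not isolated)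
Conditions: 3, LDA (2.2 equiv), THF, 0 °C; then 2, −78 °C; AcOH quench at −78 °C
Reagents that add atoms: none
Why: Acetoacetate dianion aldol, in which the more reactive terminal carbanion should add 1,2 to the aldehyde at low temperature; the two stereocentres formed without control are both erased in steps 3 and 4.

Step 3
Reactants: 5 1-tert-butyl 8-ethyl (2E)-4-hydroxy-3,7-dimethyl-6-oxooct-2-enedioate
Product: 6 1-tert-butyl 8-ethyl (2E)-3,7-dimethyl-4,6-dioxooct-2-enedioate (largely enolised)
Conditions: Dess–Martin periodinane (1.3 equiv), CH2Cl2, 0 °C to rt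
Reagents that add atoms: none
Why: Dess–Martin oxidation of the secondary allylic alcohol to the ketone under neutral conditions, which should leave the E alkene and the tert-butyl ester untouched.

Step 4
Reactants: 6 1-tert-butyl 8-ethyl (2E)-3,7-dimethyl-4,6-dioxooct-2-enedioate
Product: 7 tert-butyl (2E)-3-(4-hydroxy-3-methyl-2-oxo-2H-pyran-6-yl)but-2-enoate
Conditions: DBU (1.5 equiv), toluene, rt to 60 °C; 1 M HCl work-up
Reagents that add atoms: none
Why: Base-mediated lactonisation of a 3,5-diketo ester, in which the enol oxygen at C4 of the chain attacks the ethyl ester (six-membered acyl substitution, loss of ethanol), driven by formation of the stabilised pyronate; the hindered tert-butyl ester should not take part.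

Step 5
Reactants: 7 tert-butyl (2E)-3-(4-hydroxy-3-methyl-2-oxo-2H-pyran-6-yl)but-2-enoate
Product: 8 tert-butyl (2E)-3-(4-methoxy-3-methyl-2-oxo-2H-pyran-6-yl)but-2-enoate
Conditions: Me2SO4 (1.5 equiv), K2CO3 (2 equiv), acetone, rt to 40 °C
Reagents that add atoms: dimethyl sulfate, COS(=O)(=O)OC
Why: O-Methylation of a 3-alkyl-4-hydroxy-2-pyrone with dimethyl sulfate and carbonate, conditions that should favour the 4-methoxy-2-pyrone over the 2-methoxy-4-pyrone isomer.

Step 6
Reactants: 8 tert-butyl (2E)-3-(4-methoxy-3-methyl-2-oxo-2H-pyran-6-yl)but-2-enoate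
Product: 9 (2E)-3-(4-methoxy-3-methyl-2-oxo-2H-pyran-6-yl)but-2-enoic acid
Conditions: TFA/CH2Cl2 (1:4), 0 °C to rt
Reagents that add atoms: none
Why: Acidolysis of the tert-butyl ester with loss of isobutene, which avoids any hydroxide in the presence of the pyrone and should not affect the alkene geometry.

Step 7
Reactants: 9 (2E)-3-(4-methoxy-3-methyl-2-oxo-2H-pyran-6-yl)but-2-enoic acid (2.1 equiv); 10 naphthalene-1,8-diol
Product: 12 naphthalene-1,8-diyl bis[(2E)-3-(4-methoxy-3-methyl-2-oxo-2H-pyran-6-yl)but-2-enoate], via mono-ester 11 (not isolated)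
Conditions: DCC (2.2 equiv), DMAP (0.2 equiv), CH2Cl2, 0 °C to rt, dark
Reagents that add atoms: none
Why: Steglich esterification of both peri hydroxyls, the known way to naphthalene-1,8-diyl bis(3-arylacrylates); no acid chloride is involved, so the E geometry should be kept.

Step 8
Reactants: 12 naphthalene-1,8-diyl bis[(2E)-3-(4-methoxy-3-methyl-2-oxo-2H-pyran-6-yl)but-2-enoate]
Product: 13 naphthalene-1,8-diyl (1R,2S,3R,4S)-3,4-bis(4-methoxy-3-methyl-2-oxo-2H-pyran-6-yl)-3,4-dimethylcyclobutane-1,2-dicarboxylate (cyclic diester, meso)
Conditions: hν (365 nm LED), neat crystalline film between borosilicate plates, N2, rt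
Reagents that add atoms: none
Why: Light of 365 nm is absorbed only by the 6-alkenyl-2-pyrone/enoate chromophore; the excited arm forms an intramolecular excimer with the second arm, which the two peri oxygens of the naphthalene (about 2.5 Å apart) hold parallel and face to face, and the pair collapses by a suprafacial [2+2] cycloaddition of the two CH=C(CH3) bonds, so that the CH–CH bond and the bond between the two fully substituted carbons are made in the same event. The closest known reaction type is the template-directed [2+2] photodimerisation of naphthalene-1,8-diyl bis(cinnamates) to β-truxinates, applied here to a β-methyl-β-pyronyl acrylate. Two rings close: the cyclobutane by the cycloaddition itself, and the temporary nine-membered dilactone (two ester groups, the new CH–CH bond and the peri carbons C1, C8a, C8), which is completed by that same CH–CH bond, so no separate medium-ring closure is needed. All four stereocentres arise here: within each half the pyronyl is trans to the ester carbonyl because the E geometry of each alkene is carried over by the stereospecific addition, and between the halves the two esters and the two pyronyls are cis because only the syn, mirror-image stacking fits the template; the product is meso, so no absolute control is required. The step needs head-to-head regiochemistry, syn over anti orientation, reaction at the exocyclic C=C and not at the pyrone C5=C6 bond, and no E/Z isomerisation; the first two follow from anchoring both carboxyl ends on neighbouring peri positions, the third from the fact that only the enoate double bonds next to the anchor lie within about 4 Å of each other, and the last from the restricted motion in the crystal. The cyclobutane product no longer absorbs at 365 nm, which should protect the now isolated pyrone rings from secondary photoreactions.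

Step 9
Reactants: 13 naphthalene-1,8-diyl (1R,2S,3R,4S)-3,4-bis(4-methoxy-3-methyl-2-oxo-2H-pyran-6-yl)-3,4-dimethylcyclobutane-1,2-dicarboxylate
Product: 15 (1R,2S,3R,4S)-3,4-bis(4-methoxy-3-methyl-2-oxo-2H-pyran-6-yl)-3,4-dimethylcyclobutane-1,2-dicarboxylic acid (target), via half-cleaved hydroxynaphthyl mono-ester 14 (not isolated)
Conditions: LiOH·H2O (4 equiv), THF/H2O (3:1), 0 °C, short reaction time; then 1 M HCl to pH 2
Reagents that add atoms: lithium hydroxide, [Li+].[OH-]
Why: Saponification of the two aryl esters, which are far better acylating agents than the vinylogous pyrone lactones and should be cleaved at 0 °C; after the first cleavage the peri-hydroxynaphthyl group is an even better leaving group and the carboxylates formed resist enolisation, so the four stereocentres should remain as set.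

**Compound list**

1 | tert-butyl 3-methylbut-2-enoate | CC(C)=CC(=O)OC(C)(C)C | starting material
2 | tert-butyl (2E)-3-methyl-4-oxobut-2-enoate | O=C/C(C)=C/C(=O)OC(C)(C)C | intermediate
3 | ethyl 2-methyl-3-oxobutanoate (racemic) | CCOC(=O)C(C)C(C)=O | starting material
4 | dilithium 1-ethoxy-2-methylbuta-1,3-diene-1,3-diolate (dianion of 3) | [Li+].[Li+].C=C([O-])C(C)=C([O-])OCC | intermediate (not isolated)
5 | 1-tert-butyl 8-ethyl (2E)-4-hydroxy-3,7-dimethyl-6-oxooct-2-enedioate (mixture of diastereomers) | CCOC(=O)C(C)C(=O)CC(O)/C(C)=C/C(=O)OC(C)(C)C | intermediate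
6 | 1-tert-butyl 8-ethyl (2E)-3,7-dimethyl-4,6-dioxooct-2-enedioate | CCOC(=O)C(C)C(=O)CC(=O)/C(C)=C/C(=O)OC(C)(C)C | intermediate
7 | tert-butyl (2E)-3-(4-hydroxy-3-methyl-2-oxo-2H-pyran-6-yl)but-2-enoate | Oc1cc(/C(C)=C/C(=O)OC(C)(C)C)oc(=O)c1C | intermediate
8 | tert-butyl (2E)-3-(4-methoxy-3-methyl-2-oxo-2H-pyran-6-yl)but-2-enoate | COc1cc(/C(C)=C/C(=O)OC(C)(C)C)oc(=O)c1C | intermediate
9 | (2E)-3-(4-methoxy-3-methyl-2-oxo-2H-pyran-6-yl)but-2-enoic acid | COc1cc(/C(C)=C/C(=O)O)oc(=O)c1C | intermediate
10 | naphthalene-1,8-diol | Oc1cccc2cccc(O)c12 | starting material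
11 | 8-hydroxynaphthalen-1-yl (2E)-3-(4-methoxy-3-methyl-2-oxo-2H-pyran-6-yl)but-2-enoate | COc1cc(/C(C)=C/C(=O)Oc2cccc3cccc(O)c23)oc(=O)c1C | intermediate (not isolated)
12 | naphthalene-1,8-diyl bis[(2E)-3-(4-methoxy-3-methyl-2-oxo-2H-pyran-6-yl)but-2-enoate] | COc1cc(/C(C)=C/C(=O)Oc2cccc3cccc(OC(=O)/C=C(C)/c4cc(OC)c(C)c(=O)o4)c23)oc(=O)c1C | intermediate
13 | naphthalene-1,8-diyl (1R,2S,3R,4S)-3,4-bis(4-methoxy-3-methyl-2-oxo-2H-pyran-6-yl)-3,4-dimethylcyclobutane-1,2-dicarboxylate (meso cyclic diester) | COc1cc([C@@]2(C)[C@@H]3C(=O)Oc4cccc5cccc(OC(=O)[C@@H]3[C@@]2(C)c2cc(OC)c(C)c(=O)o2)c45)oc(=O)c1C | intermediate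
14 | 2-[(8-hydroxynaphthalen-1-yl)oxycarbonyl]-3,4-bis(4-methoxy-3-methyl-2-oxo-2H-pyran-6-yl)-3,4-dimethylcyclobutane-1-carboxylic acid (racemic, one enantiomer drawn) | COc1cc([C@@]2(C)[C@H](C(=O)O)[C@H](C(=O)Oc3cccc4cccc(O)c34)[C@@]2(C)c2cc(OC)c(C)c(=O)o2)oc(=O)c1C | intermediate (not isolated)
15 | (1R,2S,3R,4S)-3,4-bis(4-methoxy-3-methyl-2-oxo-2H-pyran-6-yl)-3,4-dimethylcyclobutane-1,2-dicarboxylic acid (meso) | COc1cc([C@@]2(C)[C@H](C(=O)O)[C@H](C(=O)O)[C@@]2(C)c2cc(OC)c(C)c(=O)o2)oc(=O)c1C | target

**Step count and risks**

Total step count: 9. Longest linear sequence: 9 steps (1 to 15); two molecules of 9 are combined in step 7.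

The three steps most likely to fail:

Step 8 (key step). The trisubstituted enoates may undergo E/Z photoisomerisation before the bonds form, the crystal may hold the two arms in a conformation that keeps the alkenes apart, or the joining of two fully substituted carbons may be slow enough to let photoreactions of the pyrone ring compete. The fallback replaces the covalent template by a non-covalent one and sets out from compound 9. With half an equivalent of ethane-1,2-diamine in methanol, 9 should crystallise as the 2:1 double salt, ethane-1,2-diaminium bis[(2E)-3-(4-methoxy-3-methyl-2-oxo-2H-pyran-6-yl)but-2-enoate] F1, a salt type in which the gauche diammonium ion is known to hold two cinnamate-type anions head to head. Irradiation of the crystals at 365 nm should give the ethane-1,2-diaminium salt of the cyclobutanedicarboxylate F2, and acidification with 1 M HCl comes back to the route at compound 15, bypassing 12 and 13.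

Step 9. Hydroxide may attack a pyrone lactone carbonyl (ring opening), or base may epimerise a centre alpha to an ester before that ester is cleaved. The fallback unmasks the acids without hydroxide in two operations and sets out from compound 13. Transesterification with allyl alcohol (catalytic K2CO3, THF, rt) should release the template and give diallyl (1R,2S,3R,4S)-3,4-bis(4-methoxy-3-methyl-2-oxo-2H-pyran-6-yl)-3,4-dimethylcyclobutane-1,2-dicarboxylate F3. Palladium-catalysed deallylation (Pd(PPh3)4, morpholine, THF, rt) then comes back to the route at compound 15 under neutral conditions.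

Step 2. The dianion may add in conjugate fashion to the doubly activated alkene of 2, or abstract a proton from its allylic methyl group, instead of adding to the aldehyde. The fallback uses a neutral nucleophile under Lewis acid activation and sets out from compound 3. Silylation (TMSCl, Et3N) should give ethyl 2-methyl-3-(trimethylsilyloxy)but-2-enoate F4, and deprotonation with LDA followed by TMSCl should give 1-ethoxy-2-methyl-1,3-bis(trimethylsilyloxy)buta-1,3-diene F5. A vinylogous Mukaiyama aldol of F5 with aldehyde 2 (TiCl4, CH2Cl2, −78 °C, aqueous work-up) comes back to the route at compound 5.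

**Further compounds**

F1 | step 8 | ethane-1,2-diaminium bis[(2E)-3-(4-methoxy-3-methyl-2-oxo-2H-pyran-6-yl)but-2-enoate] | [NH3+]CC[NH3+].COc1cc(/C(C)=C/C(=O)[O-])oc(=O)c1C.COc1cc(/C(C)=C/C(=O)[O-])oc(=O)c1C
F2 | step 8 | ethane-1,2-diaminium (1R,2S,3R,4S)-3,4-bis(4-methoxy-3-methyl-2-oxo-2H-pyran-6-yl)-3,4-dimethylcyclobutane-1,2-dicarboxylate | [NH3+]CC[NH3+].COc1cc([C@@]2(C)[C@H](C(=O)[O-])[C@H](C(=O)[O-])[C@@]2(C)c2cc(OC)c(C)c(=O)o2)oc(=O)c1C
F3 | step 9 | diallyl (1R,2S,3R,4S)-3,4-bis(4-methoxy-3-methyl-2-oxo-2H-pyran-6-yl)-3,4-dimethylcyclobutane-1,2-dicarboxylate | COc1cc([C@@]2(C)[C@H](C(=O)OCC=C)[C@H](C(=O)OCC=C)[C@@]2(C)c2cc(OC)c(C)c(=O)o2)oc(=O)c1C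
F4 | step 2 | ethyl 2-methyl-3-(trimethylsilyloxy)but-2-enoate (E/Z mixture) | CCOC(=O)C(C)=C(C)O[Si](C)(C)C
F5 | step 2 | 1-ethoxy-2-methyl-1,3-bis(trimethylsilyloxy)buta-1,3-diene (E/Z mixture) | CCOC(O[Si](C)(C)C)=C(C)C(=C)O[Si](C)(C)C
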